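## Plan

1. Retrosynthesis: the six O-protecting groups and the C4–vinyl bond of the 4-hydroxystyryl arm (Heck) are cut first. Then the O1–C7a and C3–C3a bonds of the dihydrobenzofuran are cut together, leaving 3-bromo-5-methoxybenzyne and a trans-2,3-diaryloxirane. The oxirane goes back to an E-stilbene, and that to an aryl bromide and a styrene.
2. Forward: the rings on C2 and C3 are joined as a stilbene and epoxidised. Ring A (the benzo ring) is made separately as an ortho-silylaryl triflate. The aryne inserts into one epoxide C–O bond and so closes the dihydrofuran ring onto ring A. Demethylation/acetylation, Heck coupling at C4 and global hydrolysis finish the route.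
3. Enabling feature: the O-bearing C7a and the C-bearing C3a are neighbouring carbons of ring A, the two ends of an aryne. O1–C2–C3 is an oxirane in disguise in which C3 is benzylic and can give up its oxygen. C4, next to C3a, can carry Br in place of the styryl arm, so Br first polarises the aryne and then serves as the coupling handle.
4. Helpers: two tosyl groups on the catechol ring decide which benzylic C–O bond survives and are removed at the end. The C4 bromine is used up in the Heck step.
5. Stereochemistry: the Shi epoxidation sets the (2R,3R)-oxirane. C2 never breaks its C–O bond, and C3 is re-formed with retention, trans to the C2 aryl group, which gives (2S,3S). Both Heck reactions give E-alkenes.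

Key step: step 6

Remark: the target SMILES is read as the trans-(2S,3S)-2,3-dihydrobenzofuran (numbering O1, C2, C3, C3a, C4–C7, C7a). Compounds 1, 3, 6, 16 and the D-fructose-derived Shi ketone are assumed to be purchasable.

## Route

Step 1
Reactants: 1 4-bromobenzene-1,2-diol
Product: 2 4-bromo-1,2-phenylene bis(4-methylbenzenesulfonate)
Conditions: TsCl (2.3 equiv), Et3N, 4-(dimethylamino)pyridine (cat.), CH2Cl2, 0 °C → rt
Reagents that add atoms: 4-methylbenzenesulfonyl chloride (TsCl), Cc1ccc(cc1)S(=O)(=O)Cl
Why: O-sulfonylation of both phenols with a sulfonyl chloride and an amine base is routine, and the two tosyloxy groups are put on here as the electron-withdrawing helpers that later steer the epoxide opening.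

Step 2
Reactants: 2 4-bromo-1,2-phenylene bis(4-methylbenzenesulfonate); 3 1-ethenyl-3,5-dimethoxybenzene
Product: 4 4-[(E)-2-(3,5-dimethoxyphenyl)ethenyl]-1,2-phenylene bis(4-methylbenzenesulfonate)
Conditions: Pd(OAc)2 (3 mol %), P(o-tol)3, Et3N, DMF, 100 °C
Reagents that add atoms: none
Why: Mizoroki–Heck reaction, in which zerovalent palladium inserts into the electron-poor C–Br bond (aryl tosylates are inert to this catalyst), adds syn to the terminal carbon of the styrene and leaves by syn-β-hydride elimination to give the E-stilbene.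

Step 3
Reactants: 4 4-[(E)-2-(3,5-dimethoxyphenyl)ethenyl]-1,2-phenylene bis(4-methylbenzenesulfonate)
Product: 5 4-[(2R,3R)-3-(3,5-dimethoxyphenyl)oxiran-2-yl]-1,2-phenylene bis(4-methylbenzenesulfonate)
Conditions: 1,2:4,5-di-O-isopropylidene-β-D-erythro-2,3-hexodiulo-2,6-pyranose (D-fructose-derived Shi ketone, 30 mol %), KHSO5 (as 2KHSO5·KHSO4·K2SO4), K2CO3, Bu4NHSO4 (cat.), MeCN–CH2(OMe)2 / aq. Na2B4O7–Na2(EDTA) buffer, pH 10.5, 0 °C
Reagents that add atoms: potassium peroxymonosulfate (KHSO5), [K+].[O-]S(=O)(=O)OO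
Why: Shi asymmetric epoxidation, in which the chiral dioxirane formed from the ketone transfers oxygen to the E-alkene through a spiro transition state that gives the (R,R)-oxirane from trans-1,2-diaryl alkenes, so the catalyst sets both epoxide stereocentres.

Step 4
Reactants: 6 2,6-dibromo-4-methoxyphenol
Product: 7 (2,6-dibromo-4-methoxyphenoxy)trimethylsilane
Conditions: HMDS, THF, 70 °C; volatiles removed in vacuo
Reagents that add atoms: hexamethyldisilazane (HMDS), C[Si](C)(C)N[Si](C)(C)C
Why: O-silylation of a phenol with HMDS is clean and gives only ammonia beside the silyl ether, which can be used crude.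

Step 5
Reactants: 7 (2,6-dibromo-4-methoxyphenoxy)trimethylsilane
Product: 10 2-bromo-4-methoxy-6-(trimethylsilyl)phenyl trifluoromethanesulfonate, via aryllithium 8 (not isolated), via lithium phenolate 9 (not isolated)
Conditions: n-BuLi (1.05 equiv), THF, −100 → −80 °C; then Tf2O, −100 °C → rt
Reagents that add atoms: trifluoromethanesulfonic anhydride (Tf2O), O=S(=O)(OS(=O)(=O)C(F)(F)F)C(F)(F)F
Why: bromine–lithium exchange at one of the two equivalent bromines, anionic silyl shift from O to C (retro-Brook rearrangement) and O-triflation of the phenolate is the standard entry to ortho-silylaryl triflates (Kobayashi aryne precursors), the symmetry of 7 leaving no regiochemical question and the second bromine staying as the directing group.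

Step 6
Reactants: 5 4-[(2R,3R)-3-(3,5-dimethoxyphenyl)oxiran-2-yl]-1,2-phenylene bis(4-methylbenzenesulfonate); 10 2-bromo-4-methoxy-6-(trimethylsilyl)phenyl trifluoromethanesulfonate
Product: 13 4-[(2S,3S)-4-bromo-3-(3,5-dimethoxyphenyl)-6-methoxy-2,3-dihydro-1-benzofuran-2-yl]-1,2-phenylene bis(4-methylbenzenesulfonate), via aryne 11 (not isolated), via oxiranium zwitterion 12 (not isolated)
Conditions: CsF (4 equiv), MeCN–toluene 1:3, 25 → 40 °C; 10 (2.5 equiv) added over 6 h to 5
Reagents that add atoms: none
Why: Proposed new method: fluoride removes the silyl group of 10 and triflate leaves to give aryne 11, the oxirane oxygen of 5 adds to the strained triple bond to give zwitterion 12 (O-aryl oxiranium with a carbanion on the neighbouring ring carbon), and 12 then breaks its C–O bond to the 3,5-dimethoxybenzylic carbon while the carbanion bonds to that carbon, so that the aryne is inserted into one C–O bond of the epoxide in a formal (3+2) annulation that makes O1–C7a and C3–C3a in one operation. The closest known reaction type is the fluoride-induced insertion of benzyne into the benzylic C–O bond of a monoaryl oxirane of the styrene oxide kind, which gives a 3-aryl-2,3-dihydrobenzofuran, and what is new is its use on an enantioenriched trans-2,3-diaryloxirane with a choice between two benzylic C–O bonds and with transfer of the epoxide configuration. The one ring that closes, the dihydrofuran ring, closes by collapse of the aryl carbanion onto the benzylic carbon that is losing oxygen, a five-membered ring closure within a tight zwitterion, because a backside displacement through so short a tether is impossible. C2 keeps its C–O bond and with it the configuration set in step 3, and C3 is re-formed with retention because the carbanion sits on the departing oxygen and bonds to the face that this oxygen leaves, a course that the C2 aryl group reinforces by holding the 3,5-dimethoxyphenyl group on the opposite face of the new ring (trans), so that (2R,3R)-5 should give (2S,3S)-13. The step needs the oxygen to add to the aryne carbon that becomes C7a, which the groups beside the triple bond secure, since bromine on C4 withdraws σ-electrons, distorts the aryne so that the remote carbon is the electrophilic one, stabilises the carbanion that develops next to it at C3a and shields that carbon, whereas hydrogen on C7 does none of this and the methoxy group one carbon further away has only a weak influence. It also needs the C–O bond at the 3,5-dimethoxybenzylic carbon to be the one that breaks, which the two sulfonyloxy groups secure by destabilising positive charge at the other benzylic carbon, and it needs ring closure to outrun capture of 12 by fluoride or loss of bromide, which slow aryne generation at low fluoride concentration and the intramolecular nature of the collapse favour.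

Step 7
Reactants: 13 4-[(2S,3S)-4-bromo-3-(3,5-dimethoxyphenyl)-6-methoxy-2,3-dihydro-1-benzofuran-2-yl]-1,2-phenylene bis(4-methylbenzenesulfonate)
Product: 15 4-[(2S,3S)-6-acetoxy-3-(3,5-diacetoxyphenyl)-4-bromo-2,3-dihydro-1-benzofuran-2-yl]-1,2-phenylene bis(4-methylbenzenesulfonate), via triphenol 14 (not isolated)
Conditions: BBr3 (6 equiv), CH2Cl2, −78 → 0 °C; ice-water work-up; then Ac2O, pyridine, 4-(dimethylamino)pyridine (cat.), CH2Cl2, rt
Reagents that add atoms: acetic anhydride, CC(=O)OC(C)=O
Why: Lewis acid cleavage of the three aryl methyl ethers with BBr3 (boron on oxygen, bromide on methyl) is done before any stilbene is present and while the tosylates keep the C2 aryl ring electron-poor so that the benzylic C2–O1 bond should not ionise, and acetylation of the crude triphenol gives a stable bromide for the coupling without touching either stereocentre.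

Step 8
Reactants: 15 4-[(2S,3S)-6-acetoxy-3-(3,5-diacetoxyphenyl)-4-bromo-2,3-dihydro-1-benzofuran-2-yl]-1,2-phenylene bis(4-methylbenzenesulfonate); 16 4-ethenylphenyl acetate
Product: 17 4-[(2S,3S)-6-acetoxy-4-[(E)-2-(4-acetoxyphenyl)ethenyl]-3-(3,5-diacetoxyphenyl)-2,3-dihydro-1-benzofuran-2-yl]-1,2-phenylene bis(4-methylbenzenesulfonate)
Conditions: Pd2(dba)3 (2.5 mol %), [HP(t-Bu)3]BF4 (10 mol %), Cy2NMe, 1,4-dioxane, 80 °C
Reagents that add atoms: none
Why: Mizoroki–Heck reaction with the bulky electron-rich phosphine P(t-Bu)3, which lets zerovalent palladium insert into the hindered ortho-substituted C4–Br bond at moderate temperature while aryl tosylates and acetates are left alone, and which gives the E-alkene by insertion at the terminal alkene carbon and syn-β-hydride elimination.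

Step 9
Reactants: 17 4-[(2S,3S)-6-acetoxy-4-[(E)-2-(4-acetoxyphenyl)ethenyl]-3-(3,5-diacetoxyphenyl)-2,3-dihydro-1-benzofuran-2-yl]-1,2-phenylene bis(4-methylbenzenesulfonate)
Product: 18 scirpusin A, 4-[(2S,3S)-3-(3,5-dihydroxyphenyl)-6-hydroxy-4-[(E)-2-(4-hydroxyphenyl)ethenyl]-2,3-dihydro-1-benzofuran-2-yl]benzene-1,2-diol
Conditions: aq. KOH (2 M, excess), 1,4-dioxane, degassed, argon, 60 °C; then 1 M HCl to pH 3 at 0 °C
Reagents that add atoms: none
Why: saponification of the four aryl acetates and hydroxide attack at sulfur of the two aryl tosylates (S–O cleavage, so each aryl oxygen stays) should free all six phenols in one operation, the stereocentres being not acidic enough to suffer and any reversible ring opening through a para-quinone methide reclosing to the same trans isomer because C3 is untouched.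

## Compound list

1 | 4-bromobenzene-1,2-diol (4-bromocatechol) | Oc1ccc(Br)cc1O | starting material
2 | 4-bromo-1,2-phenylene bis(4-methylbenzenesulfonate) | Brc1ccc(OS(=O)(=O)c2ccc(C)cc2)c(OS(=O)(=O)c2ccc(C)cc2)c1 | intermediate
3 | 1-ethenyl-3,5-dimethoxybenzene (3,5-dimethoxystyrene) | COc1cc(C=C)cc(OC)c1 | starting material
4 | 4-[(E)-2-(3,5-dimethoxyphenyl)ethenyl]-1,2-phenylene bis(4-methylbenzenesulfonate) | COc1cc(/C=C/c2ccc(OS(=O)(=O)c3ccc(C)cc3)c(OS(=O)(=O)c3ccc(C)cc3)c2)cc(OC)c1 | intermediate
5 | 4-[(2R,3R)-3-(3,5-dimethoxyphenyl)oxiran-2-yl]-1,2-phenylene bis(4-methylbenzenesulfonate) (trans-epoxide) | Cc1ccc(cc1)S(=O)(=O)Oc1ccc(cc1OS(=O)(=O)c1ccc(C)cc1)[C@H]1O[C@@H]1c1cc(OC)cc(OC)c1 | intermediate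
6 | 2,6-dibromo-4-methoxyphenol | COc1cc(Br)c(O)c(Br)c1 | starting material
7 | (2,6-dibromo-4-methoxyphenoxy)trimethylsilane | COc1cc(Br)c(O[Si](C)(C)C)c(Br)c1 | intermediate
8 | [3-bromo-5-methoxy-2-(trimethylsilyloxy)phenyl]lithium | [Li]c1cc(OC)cc(Br)c1O[Si](C)(C)C | intermediate
9 | lithium 2-bromo-4-methoxy-6-(trimethylsilyl)phenolate | [Li+].[O-]c1c(Br)cc(OC)cc1[Si](C)(C)C | intermediate
10 | 2-bromo-4-methoxy-6-(trimethylsilyl)phenyl trifluoromethanesulfonate | COc1cc(Br)c(OS(=O)(=O)C(F)(F)F)c(c1)[Si](C)(C)C | intermediate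
11 | 3-bromo-5-methoxybenzyne (1-bromo-5-methoxy-2,3-didehydrobenzene) | COC1=CC#CC(Br)=C1 | intermediate
12 | O-aryl oxiranium zwitterion: oxirane oxygen of 5 bonded to C1 of a 3-bromo-5-methoxyphenyl ring whose C2, between O+ and C–Br, is the carbanion; oxirane carbons arranged as in 5 | Cc1ccc(cc1)S(=O)(=O)Oc1ccc(cc1OS(=O)(=O)c1ccc(C)cc1)[C@H]1[O+](c2cc(OC)cc(Br)[c-]2)[C@@H]1c1cc(OC)cc(OC)c1 | intermediate
13 | 4-[(2S,3S)-4-bromo-3-(3,5-dimethoxyphenyl)-6-methoxy-2,3-dihydro-1-benzofuran-2-yl]-1,2-phenylene bis(4-methylbenzenesulfonate) | Brc1cc(OC)cc2c1[C@H](c1cc(OC)cc(OC)c1)[C@@H](c1ccc(OS(=O)(=O)c3ccc(C)cc3)c(OS(=O)(=O)c3ccc(C)cc3)c1)O2 | intermediate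
14 | 4-[(2S,3S)-4-bromo-3-(3,5-dihydroxyphenyl)-6-hydroxy-2,3-dihydro-1-benzofuran-2-yl]-1,2-phenylene bis(4-methylbenzenesulfonate) | Brc1cc(O)cc2c1[C@H](c1cc(O)cc(O)c1)[C@@H](c1ccc(OS(=O)(=O)c3ccc(C)cc3)c(OS(=O)(=O)c3ccc(C)cc3)c1)O2 | intermediate
15 | 4-[(2S,3S)-6-acetoxy-3-(3,5-diacetoxyphenyl)-4-bromo-2,3-dihydro-1-benzofuran-2-yl]-1,2-phenylene bis(4-methylbenzenesulfonate) | Brc1cc(OC(C)=O)cc2c1[C@H](c1cc(OC(C)=O)cc(OC(C)=O)c1)[C@@H](c1ccc(OS(=O)(=O)c3ccc(C)cc3)c(OS(=O)(=O)c3ccc(C)cc3)c1)O2 | intermediate
16 | 4-ethenylphenyl acetate (4-acetoxystyrene) | CC(=O)Oc1ccc(C=C)cc1 | starting material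
17 | 4-[(2S,3S)-6-acetoxy-4-[(E)-2-(4-acetoxyphenyl)ethenyl]-3-(3,5-diacetoxyphenyl)-2,3-dihydro-1-benzofuran-2-yl]-1,2-phenylene bis(4-methylbenzenesulfonate) | CC(=O)Oc1ccc(/C=C/c2cc(OC(C)=O)cc3c2[C@H](c2cc(OC(C)=O)cc(OC(C)=O)c2)[C@@H](c2ccc(OS(=O)(=O)c4ccc(C)cc4)c(OS(=O)(=O)c4ccc(C)cc4)c2)O3)cc1 | intermediate
18 | scirpusin A, 4-[(2S,3S)-3-(3,5-dihydroxyphenyl)-6-hydroxy-4-[(E)-2-(4-hydroxyphenyl)ethenyl]-2,3-dihydro-1-benzofuran-2-yl]benzene-1,2-diol | Oc1ccc(/C=C/c2cc(O)cc3c2[C@H](c2cc(O)cc(O)c2)[C@@H](c2ccc(O)c(O)c2)O3)cc1 | target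

## Step count and risks

Total step count: 9. Longest linear sequence: 7 steps (steps 1, 2, 3, 6, 7, 8, 9 from compound 1).

The three steps most likely to fail:

1. Step 6 (proposed new method). The oxirane is a weak nucleophile, so the aryne may be consumed by fluoride or by its own oligomerisation before it is intercepted. The oxiranium may open at the wrong benzylic carbon or be captured by fluoride. Bond rotation in the opened zwitterion may erode the trans selectivity. The fallback uses known reaction types, sets out from 4 and comes back at 14.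
   - Stilbene 4 is epoxidised under the conditions of step 3 with the enantiomeric ketone, 1,2:4,5-di-O-isopropylidene-β-L-erythro-2,3-hexodiulo-2,6-pyranose (available from L-sorbose), to give 4-[(2S,3S)-3-(3,5-dimethoxyphenyl)oxiran-2-yl]-1,2-phenylene bis(4-methylbenzenesulfonate) F1.
   - Friedel–Crafts ring opening of F1 by 5-bromobenzene-1,3-diol (Oc1cc(O)cc(Br)c1) in hexafluoroisopropanol, or with catalytic BF3·OEt2 in CH2Cl2 at −78 °C, should occur with inversion at the 3,5-dimethoxybenzylic carbon (the same electronic bias) through the ring position para to one hydroxyl and ortho to the other. This gives 4-[(1R,2S)-2-(2-bromo-4,6-dihydroxyphenyl)-2-(3,5-dimethoxyphenyl)-1-hydroxyethyl]-1,2-phenylene bis(4-methylbenzenesulfonate) F2.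
   - Mitsunobu cyclisation (PPh3, diisopropyl azodicarboxylate, THF) closes O1–C2 with inversion and gives 4-[(2S,3S)-4-bromo-3-(3,5-dimethoxyphenyl)-6-hydroxy-2,3-dihydro-1-benzofuran-2-yl]-1,2-phenylene bis(4-methylbenzenesulfonate) F3. The two inversions from the enantiomeric epoxide lead to the same (2S,3S) series.
   - BBr3 as in step 7 converts F3 into triphenol 14, which is acetylated to 15 as in the route.

2. Step 8. Oxidative addition into the hindered C4–Br bond beside the C3 diarylmethine may be slow, so that hydrodebromination or decomposition of the styrene partner competes. The fallback reverses the roles of the partners, sets out from 15 and comes back at 17.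
   - Stille coupling of 15 with tributyl(vinyl)stannane (Pd(PPh3)4, toluene, 100 °C) transfers only a small vinyl group to the hindered carbon. It gives 4-[(2S,3S)-6-acetoxy-3-(3,5-diacetoxyphenyl)-4-ethenyl-2,3-dihydro-1-benzofuran-2-yl]-1,2-phenylene bis(4-methylbenzenesulfonate) F4.
   - A Heck reaction of F4 with the unhindered 4-iodophenyl acetate (CC(=O)Oc1ccc(I)cc1) under Jeffery conditions (Pd(OAc)2, Bu4NCl, NaHCO3, DMF, 60 °C) gives 17.

3. Step 9. Cleavage of the second sulfonate of the catechol unit is slow and needs heat in strong base. Under these conditions the catecholate and the hydroxystilbene may oxidise and the dihydrofuran ring may open through a para-quinone methide. The fallback moves the sulfonate cleavage ahead of the stilbene, so the last step becomes a mild transesterification. It sets out from 15 and comes back at 18.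
   - Aqueous KOH in 1,4-dioxane (60 °C, argon, then HCl) removes the three acetyl and two tosyl groups of 15 while no stilbene is present. It gives 4-[(2S,3S)-4-bromo-3-(3,5-dihydroxyphenyl)-6-hydroxy-2,3-dihydro-1-benzofuran-2-yl]benzene-1,2-diol F5.
   - Peracetylation (Ac2O, pyridine) gives 4-[(2S,3S)-6-acetoxy-3-(3,5-diacetoxyphenyl)-4-bromo-2,3-dihydro-1-benzofuran-2-yl]-1,2-phenylene diacetate F6, which is purified.
   - The Heck reaction of step 8 with 16 gives scirpusin A hexaacetate, 4-[(2S,3S)-6-acetoxy-4-[(E)-2-(4-acetoxyphenyl)ethenyl]-3-(3,5-diacetoxyphenyl)-2,3-dihydro-1-benzofuran-2-yl]-1,2-phenylene diacetate F7.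
   - K2CO3 in degassed MeOH at 0 °C → rt removes the six acetyl groups and gives 18.

## Further compounds

F1 | step 6 | 4-[(2S,3S)-3-(3,5-dimethoxyphenyl)oxiran-2-yl]-1,2-phenylene bis(4-methylbenzenesulfonate) | Cc1ccc(cc1)S(=O)(=O)Oc1ccc(cc1OS(=O)(=O)c1ccc(C)cc1)[C@@H]1O[C@H]1c1cc(OC)cc(OC)c1
F2 | step 6 | 4-[(1R,2S)-2-(2-bromo-4,6-dihydroxyphenyl)-2-(3,5-dimethoxyphenyl)-1-hydroxyethyl]-1,2-phenylene bis(4-methylbenzenesulfonate) | Cc1ccc(cc1)S(=O)(=O)Oc1ccc(cc1OS(=O)(=O)c1ccc(C)cc1)[C@H](O)[C@@H](c1cc(OC)cc(OC)c1)c1c(O)cc(O)cc1Br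
F3 | step 6 | 4-[(2S,3S)-4-bromo-3-(3,5-dimethoxyphenyl)-6-hydroxy-2,3-dihydro-1-benzofuran-2-yl]-1,2-phenylene bis(4-methylbenzenesulfonate) | Brc1cc(O)cc2c1[C@H](c1cc(OC)cc(OC)c1)[C@@H](c1ccc(OS(=O)(=O)c3ccc(C)cc3)c(OS(=O)(=O)c3ccc(C)cc3)c1)O2
F4 | step 8 | 4-[(2S,3S)-6-acetoxy-3-(3,5-diacetoxyphenyl)-4-ethenyl-2,3-dihydro-1-benzofuran-2-yl]-1,2-phenylene bis(4-methylbenzenesulfonate) | C=Cc1cc(OC(C)=O)cc2c1[C@H](c1cc(OC(C)=O)cc(OC(C)=O)c1)[C@@H](c1ccc(OS(=O)(=O)c3ccc(C)cc3)c(OS(=O)(=O)c3ccc(C)cc3)c1)O2
F5 | step 9 | 4-[(2S,3S)-4-bromo-3-(3,5-dihydroxyphenyl)-6-hydroxy-2,3-dihydro-1-benzofuran-2-yl]benzene-1,2-diol | Brc1cc(O)cc2c1[C@H](c1cc(O)cc(O)c1)[C@@H](c1ccc(O)c(O)c1)O2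
F6 | step 9 | 4-[(2S,3S)-6-acetoxy-3-(3,5-diacetoxyphenyl)-4-bromo-2,3-dihydro-1-benzofuran-2-yl]-1,2-phenylene diacetate | Brc1cc(OC(C)=O)cc2c1[C@H](c1cc(OC(C)=O)cc(OC(C)=O)c1)[C@@H](c1ccc(OC(C)=O)c(OC(C)=O)c1)O2
F7 | step 9 | scirpusin A hexaacetate, 4-[(2S,3S)-6-acetoxy-4-[(E)-2-(4-acetoxyphenyl)ethenyl]-3-(3,5-diacetoxyphenyl)-2,3-dihydro-1-benzofuran-2-yl]-1,2-phenylene diacetate | CC(=O)Oc1ccc(/C=C/c2cc(OC(C)=O)cc3c2[C@H](c2cc(OC(C)=O)cc(OC(C)=O)c2)[C@@H](c2ccc(OC(C)=O)c(OC(C)=O)c2)O3)cc1
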